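## Analysis of the target

Cyclointegrin (15) is a flavone built from ring A (C4a to C8a), the pyranone ring C (O1, C2, C3, C4) and ring B (C1' to C6'). C3 and C2' are joined by the chain C9H2–C10H2–C11(CH3)2–O, so an eight-membered oxocine ring (C2, C3, C9, C10, C11, O, C2', C1') is fused to ring C along C2–C3 and to ring B along C1'–C2'. The molecule has no stereocentre, and the only stereochemical element met on the way is the geometry of a C9=C10 alkene, which can only be cis inside the eight-membered ring. Besides the bridging oxygen on C2', three phenolic oxygens must be told apart: C7 carries a methyl ether, while the C5 hydroxyl (hydrogen-bonded to the C4 carbonyl) and the C4' hydroxyl are free. The C11–O–C2' link is an aryl tertiary-alkyl ether that SN2 chemistry cannot make, that strong acid ionises, and that is open to Claisen rearrangement and to ionisation by zerovalent palladium while it is still allylic. The hard part is the medium ring, which must be closed across the hindered C2–C1' axis with a quaternary carbon next to oxygen. The plan rests on C2 and C3 being neighbours, C2 bearing O1 and C3 bearing C9: drawn as the two carbons of an aryl ynone, they can take up the ring-A phenol oxygen at C2 and then a carbon at C3, closing ring C and the oxocine ring in one metal-mediated sequence.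

## Retrosynthetic reasoning

**C5–O–CH3 bond (15 to 13).** The 5-hydroxyl is the one phenol a Lewis acid can unmask selectively, because only its methyl ether sits peri to the C4 carbonyl. The forward reaction runs through the boron chelate 14 and leads back to 5-O-methylcyclointegrin 13. Carrying this oxygen as a methyl ether lets ring A come from the commercial aldehyde 7 and leaves exactly one free phenol on ring A for the closure of ring C. The forward step has to spare the 7-methyl ether and the tertiary C11–O–C2' ether.

**C9–C10 unsaturation and the 4'-O-benzyl group (13 to 12).** Both are removed in one hydrogenation, so 13 is traced back to the didehydro benzyl ether 12. Benzyl is chosen for the 4'-oxygen because its removal costs no extra step. The forward reaction must saturate the alkene before the allylic C11–O bond can be hydrogenolysed.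

**O1–C2 and C3–C9 bonds (12 to 11), the key disconnection.** Cutting the two bonds on either side of the C2–C3 unit removes ring C and the oxocine ring together and turns C2–C3 into the triple bond of ynone 11. No other pair of bonds removes both rings and leaves two simple arene halves. Cutting C11–O would demand etherification at a tertiary carbon during a medium-ring closure. Cutting C2–C1' would demand a hindered biaryl-type coupling to close the ring. In the forward sense the phenol oxygen must go to C2 and a carbon–metal bond at C3 must capture the terminal carbon of the tethered vinyl group. The C9=C10 alkene that the metal leaves behind costs nothing, because the hydrogenation is needed anyway.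

**Carbonyl–alkyne bond C4–C3 (11 to 10, then to 8 and 9).** Ynone 11 comes from the racemic carbinol 10 by oxidation. Carbinol 10 comes from the acetylide 9 of alkyne 6 and the phenolate 8 of aldehyde 7. This splits the molecule into a ring-A half and a ring-B half of similar size and needs no protecting group on the ring-A phenol.

**Alkyne carbon (6 to 5).** The terminal alkyne of 6 is a one-carbon homologue of aldehyde 5. The aldehyde carbon becomes C2 and the added carbon becomes C3.

**Vinyl group and C11–O bond (5 to 4, then to 1 and 3, with 3 from 2).** The vinyl group of 5 is the semi-reduced ethynyl group of 4. The tertiary ether of 4 is made at the propargylic stage, from phenol 1 and the trifluoroacetate 3 of alkynol 2, because copper catalysis allows substitution at the tertiary propargylic carbon. Semi-reduction is placed before the homologation so that the molecule never holds two alkynes.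

## Alternatives that were turned down

**Alternative 1: two-carbon ring expansion of a chromene enamine.**
- Disconnection: C9–C10 and C2–C3. The oxocine ring arises from a six-membered pyran ring.
- Forward key step: the enamine 1-[7-(benzyloxy)-2,2-dimethyl-2H-chromen-4-yl]pyrrolidine A1 adds through its β-carbon to the alkyne terminus of the aryl ethynyl ketone 1-[4-methoxy-2,6-bis(methoxymethoxy)phenyl]prop-2-yn-1-one A2. The zwitterion closes to a fused aminocyclobutene, and opening of that four-membered ring gives the benzoxocine enaminone A3. From A3, acid would remove the acetals, either of the two equivalent phenols would displace the amine to close ring C, and hydrogenation would finish.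
- For: the eight-membered ring comes from ring expansion, so there is no medium-ring cyclisation and no endo/exo question. Ring A is symmetric before closure, so the 5-hydroxyl appears free and no late demethylation is needed. On both points this alternative is stronger than the chosen route.
- Against: A1 derives from an electron-rich aryl ketone whose enamine formation is slow and competes with amine-induced opening of the pyranone ring. The nucleophilic β-carbon of A1 lies next to the gem-dimethyl carbon and still bears a hydrogen, so the zwitterion can tautomerise to an open Michael adduct instead of closing to the cyclobutene. The ring opening needs heat while an allylic tertiary ether is present. A2 itself needs protection, ethynylation and oxidation.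
- Comparison: the step count is not lower. The chosen route offers in its place a catalytic step that forms ring C in the same event and a precursor that needs no hindered enamine.

**Alternative 2: chromone annulation onto a preformed benzoxocinone.**
- Disconnection: C3–C4 and O1–C8a.
- Forward key step: the magnesium enolate of 9-(benzyloxy)-2,2-dimethyl-2,3,4,5-tetrahydro-6H-1-benzoxocin-6-one A4 is acylated at carbon by the acid chloride 2,6-difluoro-4-methoxybenzoyl chloride A5. Warming the resulting 1,3-diketone with K2CO3 lets its enol oxygen expel one of the two ortho fluorides of the A5-derived ring, which closes ring C and gives the 5-fluoro compound A6.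
- For: acylation followed by SNAr is dependable ionic chemistry for chromones, and the key step itself is more predictable than the chosen cascade. A5 is a simple symmetric acid chloride, so it does not matter which fluoride leaves.
- Against: the difficulty is only moved. A4 is an eight-membered aryl ketone with a tertiary ether, and every route to it needs its own medium-ring closure or ring expansion over several steps. The fluorine left at C5 in A6 must then be exchanged for oxygen and deprotected, which adds two more steps. C- against O-acylation of a medium-ring enolate is a further uncertainty.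
- Comparison: the route is clearly longer. The chosen route offers in its place a medium ring that is made in the same step as ring C, from a precursor five steps from purchased materials.

**Alternative 3: decarboxylative radical closure onto a 3-vinylflavone.**
- Disconnection: C10–C11.
- Forward key step: irradiation with blue light in the presence of [Ir(dF(CF3)ppy)2(dtbbpy)]PF6 and Cs2CO3 should decarboxylate the acid 2-{5-(benzyloxy)-2-[3-ethenyl-5,7-dimethoxy-4-oxo-4H-chromen-2-yl]phenoxy}-2-methylpropanoic acid A7. The tertiary α-aryloxy radical at C11 would have to add to the vinyl terminus C10 in 8-endo mode. Reduction and protonation of the C9 radical would give 4'-O-benzyl-5-O-methylcyclointegrin A8.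
- For: the tether arrives saturated, so no alkene has to be hydrogenated next to an allylic ether. On this point it is stronger than the chosen route. The tertiary ether also comes from a simple phenol alkylation.
- Against: the C11 radical of decarboxylated A7 sits five atoms from C2, the β-carbon of the chromone enone. A 5-exo attack there gives a stabilised α-keto radical and a spiro dihydrobenzofuran. It is polarity-matched for a nucleophilic radical and should be much faster than an 8-endo closure. Simple reduction of the radical to an isopropyl ether also competes. A7 requires a finished flavone, C3 halogenation, vinylation, alkylation and saponification.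
- Comparison: the precursor is about three steps longer, and A8 would still need the same two deprotections. The chosen route offers in its place a ring closure in which the competing modes are disfavoured by the substrate, not favoured by it.

Key step: step 6

Remarks on the chemistry: flavone numbering with the tether carbons C9, C10 and C11 is used for all compounds from 11 on. Compounds 1, 2 and 7 and the Ohira–Bestmann reagent are assumed to be purchased. Carbinol 10 is racemic and its stereocentre is removed in step 5.

## Route

Step 1
Reactants: 1 4-(benzyloxy)-2-hydroxybenzaldehyde; 2 2-methylbut-3-yn-2-ol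
Product: 4 4-(benzyloxy)-2-[(2-methylbut-3-yn-2-yl)oxy]benzaldehyde, via 2-methylbut-3-yn-2-yl trifluoroacetate 3 (not isolated)
Conditions: 2, (CF3CO)2O, DBU, MeCN, −5 °C; then 1, DBU, CuCl2·2H2O (1 mol %), MeCN, 0 °C
Reagents that add atoms: none
Why: Copper-catalysed propargylic substitution: the copper acetylide of 3 ionises to an allenylidene-type electrophile that the phenolate of 1 captures at the tertiary carbon. Electron-poor, chelated phenols are good substrates, and the low temperature excludes propargyl Claisen rearrangement.

Step 2
Reactants: 4 4-(benzyloxy)-2-[(2-methylbut-3-yn-2-yl)oxy]benzaldehyde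
Product: 5 4-(benzyloxy)-2-[(2-methylbut-3-en-2-yl)oxy]benzaldehyde
Conditions: H2 (1 atm), Lindlar catalyst (Pd on CaCO3 poisoned with Pb(OAc)2), quinoline, EtOAc, rt
Reagents that add atoms: none
Why: Lindlar semihydrogenation of a terminal alkyne stops at the vinyl group. The poisoned catalyst leaves the benzyl ether, the aldehyde and the tertiary C–O bond untouched.

Step 3
Reactants: 5 4-(benzyloxy)-2-[(2-methylbut-3-en-2-yl)oxy]benzaldehyde
Product: 6 4-(benzyloxy)-1-ethynyl-2-[(2-methylbut-3-en-2-yl)oxy]benzene
Conditions: dimethyl (1-diazo-2-oxopropyl)phosphonate, K2CO3, MeOH, 0 °C to rt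
Reagents that add atoms: dimethyl (1-diazo-2-oxopropyl)phosphonate, CC(=O)C(=[N+]=[N-])P(=O)(OC)OC
Why: Ohira–Bestmann homologation: methanolysis of the reagent gives the diazomethylphosphonate anion, which adds to the aldehyde, expels dimethyl phosphate and loses N2 with a 1,2-shift to give the terminal alkyne. The conditions are basic and at room temperature, far below the Claisen threshold of the aryl 1,1-dimethylallyl ether.

Step 4
Reactants: 6 4-(benzyloxy)-1-ethynyl-2-[(2-methylbut-3-en-2-yl)oxy]benzene; 7 2-hydroxy-4,6-dimethoxybenzaldehyde
Product: 10 racemic 2-{3-[4-(benzyloxy)-2-(2-methylbut-3-en-2-yloxy)phenyl]-1-hydroxyprop-2-yn-1-yl}-3,5-dimethoxyphenol, via sodium 2-formyl-3,5-dimethoxyphenolate 8 (not isolated), via lithium [4-(benzyloxy)-2-(2-methylbut-3-en-2-yloxy)phenyl]ethynide 9 (not isolated)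
Conditions: 7, NaH, THF, 0 °C; 6, n-BuLi, THF, −78 °C; combine, −78 to 0 °C; aq NH4Cl; crude product used at once
Reagents that add atoms: none
Why: 1,2-Addition of a lithium acetylide to an aldehyde. The phenol of 7 is first turned into phenolate 8 with a cheap base so that no acetylide is spent on deprotonation, and acetylide additions to salicylaldehyde phenolates are standard. The carbinol centre forms without control and is erased in step 5.

Step 5
Reactants: 10 racemic 2-{3-[4-(benzyloxy)-2-(2-methylbut-3-en-2-yloxy)phenyl]-1-hydroxyprop-2-yn-1-yl}-3,5-dimethoxyphenol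
Product: 11 3-[4-(benzyloxy)-2-(2-methylbut-3-en-2-yloxy)phenyl]-1-(2-hydroxy-4,6-dimethoxyphenyl)prop-2-yn-1-one
Conditions: MnO2 (activated, excess), CH2Cl2, rt
Reagents that add atoms: none
Why: MnO2 oxidation of a benzylic and propargylic alcohol to the ynone. The reagent is neutral and heterogeneous, so the chelated phenol does not add to the ynone and the tertiary allylic ether is not ionised.

Step 6
Reactants: 11 3-[4-(benzyloxy)-2-(2-methylbut-3-en-2-yloxy)phenyl]-1-(2-hydroxy-4,6-dimethoxyphenyl)prop-2-yn-1-one
Product: 12 4'-O-benzyl-5-O-methyl-9,10-didehydrocyclointegrin (5,7-dimethoxyflavone whose C3 is joined to C2' by a cis CH=CH–C(CH3)2–O bridge; 4'-benzyloxy)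
Conditions: Pd(OAc)2 (10 mol %), 1,4-benzoquinone (2 equiv), 4 Å MS, 1,4-dioxane/DMSO (10:1), 0.02 M, 45 °C
Reagents that add atoms: none
Why: Proposed new method: Pd(OAc)2 binds the ynone triple bond and the ring-A phenol adds anti at C2, the β-carbon of the ynone, which closes ring C in 6-endo-dig mode and leaves a C3–palladium bond; this vinylpalladium inserts the tethered vinyl group with C3 bonding to the terminal carbon C9 (8-endo-trig closure of the oxocine ring), syn β-hydride elimination from C9 (C11 is quaternary, so there is no other β-hydrogen) releases the C9=C10 alkene, and benzoquinone with the liberated AcOH returns zerovalent palladium to Pd(OAc)2. The closest known reaction type is the oxypalladation or aminopalladation of 2-alkynylphenols and 2-alkynylanilines with Heck-type trapping of the 3-palladated benzofuran or indole by an alkene; new here are the ynone substrate, which gives a chromone by six-membered oxypalladation, and the intramolecular eight-membered insertion. Oxygen should go to C2 and not to C3 (five-membered aurone-type closure) because the carbonyl polarises the bound alkyne so that C2 is the electrophilic terminus and palladium ends on the carbon next to the carbonyl group. Insertion should beat protonolysis of the C3–palladium bond because the alkene is held over C3 by the C2–C1' bond and the ortho ether, the gem-dimethyl group favours the folded conformer, and AcOH is consumed in the reoxidation so that acid does not build up. The 8-endo mode is expected over 7-exo because bonding at C10 would join the fully substituted C3 to a carbon next to quaternary C11, whereas C9 is an open CH2 terminus, which is the regiochemistry a monosubstituted alkene shows anyway. No stereocentre is formed, and the ring alkene can only be cis. The mild temperature keeps the aryl 1,1-dimethylallyl ether below its Claisen threshold, and fast reoxidation by benzoquinone keeps zerovalent palladium from ionising this tertiary allylic ether.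

Step 7
Reactants: 12 4'-O-benzyl-5-O-methyl-9,10-didehydrocyclointegrin
Product: 13 5-O-methylcyclointegrin
Conditions: H2 (1 atm), Pd/C (10 wt % Pd), EtOAc/MeOH, rt
Reagents that add atoms: none
Why: Heterogeneous catalytic hydrogenation saturates the cis-disubstituted C9=C10 alkene and hydrogenolyses the benzyl ether in one operation, as in the routine conversion of 2,2-dimethyl-2H-chromenes into chromans. The tetrasubstituted C2=C3 bond of the chromone is not reduced at 1 atm.

Step 8
Reactants: 13 5-O-methylcyclointegrin
Product: 15 cyclointegrin, via 4',5-bis-O-(dichloroboryl)cyclointegrin 14 (not isolated)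
Conditions: BCl3 (2.2 equiv), CH2Cl2, −78 to −20 °C; then H2O, 0 °C
Reagents that add atoms: none
Why: Chelation-directed demethylation: BCl3 bridges the C4 carbonyl and the peri 5-methoxy oxygen, chloride removes the methyl group, and water hydrolyses the boron aryloxides of 14. One equivalent of BCl3 is taken up by the free 4'-phenol. The 7-methyl ether and the tertiary alkyl aryl ether have no chelating carbonyl and should not react at low temperature, as tertiary ethers of the 2,2-dimethylchroman type routinely survive boron trihalide demethylations.

## Compound list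

1 | 4-(benzyloxy)-2-hydroxybenzaldehyde | O=Cc1ccc(OCc2ccccc2)cc1O | starting material
2 | 2-methylbut-3-yn-2-ol | CC(C)(O)C#C | starting material
3 | 2-methylbut-3-yn-2-yl trifluoroacetate | CC(C)(C#C)OC(=O)C(F)(F)F | intermediate (not isolated)
4 | 4-(benzyloxy)-2-[(2-methylbut-3-yn-2-yl)oxy]benzaldehyde | O=Cc1ccc(OCc2ccccc2)cc1OC(C)(C)C#C | intermediate
5 | 4-(benzyloxy)-2-[(2-methylbut-3-en-2-yl)oxy]benzaldehyde | O=Cc1ccc(OCc2ccccc2)cc1OC(C)(C)C=C | intermediate
6 | 4-(benzyloxy)-1-ethynyl-2-[(2-methylbut-3-en-2-yl)oxy]benzene | C#Cc1ccc(OCc2ccccc2)cc1OC(C)(C)C=C | intermediate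
7 | 2-hydroxy-4,6-dimethoxybenzaldehyde | COc1cc(O)c(C=O)c(OC)c1 | starting material
8 | sodium 2-formyl-3,5-dimethoxyphenolate | [Na+].[O-]c1cc(OC)cc(OC)c1C=O | intermediate (not isolated)
9 | lithium [4-(benzyloxy)-2-(2-methylbut-3-en-2-yloxy)phenyl]ethynide | [Li+].[C-]#Cc1ccc(OCc2ccccc2)cc1OC(C)(C)C=C | intermediate (not isolated)
10 | racemic 2-{3-[4-(benzyloxy)-2-(2-methylbut-3-en-2-yloxy)phenyl]-1-hydroxyprop-2-yn-1-yl}-3,5-dimethoxyphenol | COc1cc(O)c(C(O)C#Cc2ccc(OCc3ccccc3)cc2OC(C)(C)C=C)c(OC)c1 | intermediate
11 | 3-[4-(benzyloxy)-2-(2-methylbut-3-en-2-yloxy)phenyl]-1-(2-hydroxy-4,6-dimethoxyphenyl)prop-2-yn-1-one | COc1cc(O)c(C(=O)C#Cc2ccc(OCc3ccccc3)cc2OC(C)(C)C=C)c(OC)c1 | intermediate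
12 | 4'-O-benzyl-5-O-methyl-9,10-didehydrocyclointegrin (cis ring alkene) | COc1cc(OC)c2c(=O)c3/C=C\C(C)(C)Oc4cc(OCc5ccccc5)ccc4-c3oc2c1 | intermediate
13 | 5-O-methylcyclointegrin | COc1cc(OC)c2c(=O)c3c(oc2c1)-c1ccc(O)cc1OC(C)(C)CC3 | intermediate
14 | 4',5-bis-O-(dichloroboryl)cyclointegrin | COc1cc(OB(Cl)Cl)c2c(=O)c3c(oc2c1)-c1ccc(OB(Cl)Cl)cc1OC(C)(C)CC3 | intermediate (not isolated)
15 | cyclointegrin | COc1cc(O)c2c(=O)c3c(oc2c1)-c1ccc(O)cc1OC(C)(C)CC3 | target

## Step count and least certain steps

Total: 8 steps. Longest linear sequence: 8 steps (1 to 4, 5, 6, 10, 11, 12, 13, 15; aldehyde 7 enters at step 4).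

**Step 6 (key step, proposed new method).**
- Most likely failure: protonolysis of the C3–palladium bond outruns the eight-membered insertion, so ring C closes without the C3–C9 bond.
- Further possible losses: attack of the phenol at the carbonyl-side alkyne carbon (five-membered closure), insertion with the opposite regiochemistry (seven-membered ring with an exocyclic methylene), and ionisation of the tertiary allylic ether if reoxidation of zerovalent palladium lags.
- Fallback: it uses known reaction types and closes the ring at C9=C10 instead of C3–C9. It sets out from 11 and returns at 12. Amine-catalysed 6-endo cyclisation of 11 (DMAP, DMF, rt) gives 2-[4-(benzyloxy)-2-(2-methylbut-3-en-2-yloxy)phenyl]-5,7-dimethoxy-4H-chromen-4-one F1. Deprotonation at C3 with LiN(iPr)2 in THF at −78 °C and an iodine quench gives the 3-iodoflavone F2. Stille coupling with tributyl(vinyl)stannane (Pd2(dba)3, AsPh3, CuI, DMF, 45 °C) gives the 3-ethenylflavone F3. Ring-closing metathesis with the second-generation Hoveyda–Grubbs catalyst RuCl2(H2IMes)(=CH–C6H4-2-OiPr) in dilute CH2Cl2 at 40 °C releases ethene and gives 12. This is the eight-membered counterpart of the metathesis that turns ortho-vinylaryl 1,1-dimethylallyl ethers into 2,2-dimethylchromenes.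
- Side note: F1 is also what premature protonolysis in step 6 would leave. It need not be lost, since electrophilic palladation of chromones at C3 is a known entry into oxidative Heck chemistry, but the fallback does not depend on this.

**Step 4.**
- Most likely failure: incomplete addition, because the phenolate oxygen donates into the formyl group, and ionisation of the very electron-rich benzylic and propargylic carbinol 10 on work-up (loss of water or rearrangement).
- Fallback: mask the phenol, going from 7 to 11. Silylation of 7 (iPr3SiCl, imidazole, DMF) gives 2,4-dimethoxy-6-[(triisopropylsilyl)oxy]benzaldehyde F4. Addition of acetylide 9 (THF, −78 °C) to the now fully electrophilic aldehyde gives the silyl-protected carbinol F5. MnO2 in CH2Cl2 gives the silyl-protected ynone F6. HF·pyridine buffered with pyridine in THF at 0 °C removes the silyl group without forming a free phenolate and gives 11.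

**Step 7.**
- Most likely failure: hydrogenolysis of the C11–O bond while it is still allylic, opening the oxocine ring before the alkene is saturated.
- Fallback: separate the two events, going from 12 to 13. Diimide, generated from 2-nitrobenzenesulfonohydrazide and Et3N in CH2Cl2 at rt, transfers H2 to the cis alkene in a concerted way that cannot cleave a C–O bond and gives 4'-O-benzyl-5-O-methylcyclointegrin F7, which has the same structure as A8. Hydrogenolysis of the benzyl ether over Pd/C in EtOAc then gives 13.

**Step 8.**
- Most likely failure: Lewis-acid ionisation of the tertiary C11–O bond, favoured by the extra equivalent of BCl3 that the 4'-phenol consumes, and partial cleavage of the 7-methyl ether if the mixture warms.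
- Fallback: avoid any Lewis acid at the end by carrying the C5 oxygen as a benzyl ether, going from 7 to 15. AlCl3 in CH2Cl2 at rt cleaves the second ortho methyl ether of 7 by chelation and gives 2,6-dihydroxy-4-methoxybenzaldehyde F8. One equivalent of BnBr with K2CO3 in acetone gives 2-(benzyloxy)-6-hydroxy-4-methoxybenzaldehyde F9, whose remaining phenol is chelated and unreactive. F9, deprotonated with NaH as in step 4, is combined with acetylide 9 to give the carbinol F10. MnO2 gives the ynone F11. The conditions of step 6 give 4',5-di-O-benzyl-9,10-didehydrocyclointegrin F12. Hydrogenation over Pd/C saturates C9=C10 and removes both benzyl groups to give 15 directly.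

## Further compounds

F1 | step 6 | 2-[4-(benzyloxy)-2-(2-methylbut-3-en-2-yloxy)phenyl]-5,7-dimethoxy-4H-chromen-4-one | COc1cc(OC)c2c(=O)cc(oc2c1)-c1ccc(OCc2ccccc2)cc1OC(C)(C)C=C
F2 | step 6 | 2-[4-(benzyloxy)-2-(2-methylbut-3-en-2-yloxy)phenyl]-3-iodo-5,7-dimethoxy-4H-chromen-4-one | COc1cc(OC)c2c(=O)c(I)c(oc2c1)-c1ccc(OCc2ccccc2)cc1OC(C)(C)C=C
F3 | step 6 | 2-[4-(benzyloxy)-2-(2-methylbut-3-en-2-yloxy)phenyl]-3-ethenyl-5,7-dimethoxy-4H-chromen-4-one | COc1cc(OC)c2c(=O)c(C=C)c(oc2c1)-c1ccc(OCc2ccccc2)cc1OC(C)(C)C=C
F4 | step 4 | 2,4-dimethoxy-6-[(triisopropylsilyl)oxy]benzaldehyde | COc1cc(O[Si](C(C)C)(C(C)C)C(C)C)c(C=O)c(OC)c1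
F5 | step 4 | racemic 3-[4-(benzyloxy)-2-(2-methylbut-3-en-2-yloxy)phenyl]-1-{2,4-dimethoxy-6-[(triisopropylsilyl)oxy]phenyl}prop-2-yn-1-ol | COc1cc(O[Si](C(C)C)(C(C)C)C(C)C)c(C(O)C#Cc2ccc(OCc3ccccc3)cc2OC(C)(C)C=C)c(OC)c1
F6 | step 4 | 3-[4-(benzyloxy)-2-(2-methylbut-3-en-2-yloxy)phenyl]-1-{2,4-dimethoxy-6-[(triisopropylsilyl)oxy]phenyl}prop-2-yn-1-one | COc1cc(O[Si](C(C)C)(C(C)C)C(C)C)c(C(=O)C#Cc2ccc(OCc3ccccc3)cc2OC(C)(C)C=C)c(OC)c1
F7 | step 7 | 4'-O-benzyl-5-O-methylcyclointegrin | COc1cc(OC)c2c(=O)c3c(oc2c1)-c1ccc(OCc2ccccc2)cc1OC(C)(C)CC3
F8 | step 8 | 2,6-dihydroxy-4-methoxybenzaldehyde | COc1cc(O)c(C=O)c(O)c1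
F9 | step 8 | 2-(benzyloxy)-6-hydroxy-4-methoxybenzaldehyde | COc1cc(O)c(C=O)c(OCc2ccccc2)c1
F10 | step 8 | racemic 3-(benzyloxy)-2-{3-[4-(benzyloxy)-2-(2-methylbut-3-en-2-yloxy)phenyl]-1-hydroxyprop-2-yn-1-yl}-5-methoxyphenol | COc1cc(O)c(C(O)C#Cc2ccc(OCc3ccccc3)cc2OC(C)(C)C=C)c(OCc2ccccc2)c1
F11 | step 8 | 1-[2-(benzyloxy)-6-hydroxy-4-methoxyphenyl]-3-[4-(benzyloxy)-2-(2-methylbut-3-en-2-yloxy)phenyl]prop-2-yn-1-one | COc1cc(O)c(C(=O)C#Cc2ccc(OCc3ccccc3)cc2OC(C)(C)C=C)c(OCc2ccccc2)c1
F12 | step 8 | 4',5-di-O-benzyl-9,10-didehydrocyclointegrin (cis ring alkene) | COc1cc(OCc2ccccc2)c2c(=O)c3/C=C\C(C)(C)Oc4cc(OCc5ccccc5)ccc4-c3oc2c1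
A1 | alternative 1 | 1-[7-(benzyloxy)-2,2-dimethyl-2H-chromen-4-yl]pyrrolidine | CC1(C)C=C(N2CCCC2)c2ccc(OCc3ccccc3)cc2O1
A2 | alternative 1 | 1-[4-methoxy-2,6-bis(methoxymethoxy)phenyl]prop-2-yn-1-one | C#CC(=O)c1c(OCOC)cc(OC)cc1OCOC
A3 | alternative 1 | [9-(benzyloxy)-2,2-dimethyl-6-(pyrrolidin-1-yl)-2H-1-benzoxocin-5-yl][4-methoxy-2,6-bis(methoxymethoxy)phenyl]methanone | N1(CCCC1)/C2=C(\C(=O)c3c(OCOC)cc(OC)cc3OCOC)/C=C\C(C)(C)Oc3cc(OCc4ccccc4)ccc32
A4 | alternative 2 | 9-(benzyloxy)-2,2-dimethyl-2,3,4,5-tetrahydro-6H-1-benzoxocin-6-one | O=C1CCCC(C)(C)Oc2cc(OCc3ccccc3)ccc12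
A5 | alternative 2 | 2,6-difluoro-4-methoxybenzoyl chloride | COc1cc(F)c(C(=O)Cl)c(F)c1
A6 | alternative 2 | 4'-O-benzyl-5-deoxy-5-fluorocyclointegrin | COc1cc(F)c2c(=O)c3c(oc2c1)-c1ccc(OCc2ccccc2)cc1OC(C)(C)CC3
A7 | alternative 3 | 2-{5-(benzyloxy)-2-[3-ethenyl-5,7-dimethoxy-4-oxo-4H-chromen-2-yl]phenoxy}-2-methylpropanoic acid | COc1cc(OC)c2c(=O)c(C=C)c(oc2c1)-c1ccc(OCc2ccccc2)cc1OC(C)(C)C(=O)O
A8 | alternative 3 | 4'-O-benzyl-5-O-methylcyclointegrin | COc1cc(OC)c2c(=O)c3c(oc2c1)-c1ccc(OCc2ccccc2)cc1OC(C)(C)CC3
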